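Locants (germacrane type): carbocycle C1–C10; ring A = 4,5-dihydrofuran (O, C1, C2, C3, C4); ring B = butenolide (O, C6, C7, C11, C12); C13 = CH2OAc on C11; methacrylate on O8; OH and CH3 on C10; CH3 on C4.
Retrosynthetic cuts in order: acetyl–O13; C11–C13; C5=C6 (opens the ten-membered ring); methacryloyl–O8; C7–C8 (frees ring B as a dibromobutenolide phosphonate); C1=C2 (opens ring A); the acyl C1–O bond of the resulting ester.
Feature that allows the key step: in ring A the enol ether C1=C2 sits between two fully substituted methyl carbinol carbons, C4 inside the ring and C10 on C1. Cutting C1=C2 therefore leaves the ester of a C4 tertiary homoallylic alcohol (C2–C5) with a non-enolisable C10 alpha-silyloxy acid (C1, C8–C10).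
Forward: esterification, closure of ring A, attachment of preformed ring B at C8, closure of the ten-membered ring at C5=C6, then C13. C13 comes last because a carbanion at C6 would expel any oxygen leaving group from C13.
Stereochemistry: C4 (S) from (R)-2-methylglycidol, C10 (R) from (R)-citramalic acid, C8 (S) from a catalyst-controlled CBS reduction, and the C5=C6 geometry (C4 cis to C7, E) from the ring constraint.

Key step: step 7

Remark: C6 of the butenolide phosphonate is racemic and base-labile, so all intermediates between the Ni/Cr coupling and the macrocyclisation are carried as C6 epimers and this centre disappears when C5=C6 forms; every compound that holds ring A is worked up at pH 7 or above and purified on Et3N-deactivated silica.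

Step 1
Reactants: 1 (R)-2-methylglycidol, [(2R)-2-methyloxiran-2-yl]methanol
Product: 2 tert-butyl{[(2S)-2-methyloxiran-2-yl]methoxy}diphenylsilane
Conditions: TBDPSCl, imidazole, CH2Cl2, 0 °C → rt
Reagents that add atoms: tert-butyl(chloro)diphenylsilane, CC(C)(C)[Si](Cl)(c1ccccc1)c1ccccc1
Why: Imidazole-promoted silyl ether formation at the primary alcohol leaves the epoxide and the future C4 untouched (the descriptor changes only because the priorities change).

Step 2
Reactants: 2 TBDPS glycidyl ether
Product: 3 (2S)-1-(tert-butyldiphenylsilyloxy)-2-methylpent-4-en-2-ol (C2–C5 fragment)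
Conditions: CH2=CHMgBr, CuI (10 mol %), THF, −40 → 0 °C
Reagents that add atoms: vinylmagnesium bromide, C=C[Mg]Br
Why: Copper-catalysed Grignard opening of a 2,2-disubstituted epoxide is an SN2 attack at the unsubstituted CH2, so no bond to C4 is broken and the tertiary homoallylic alcohol keeps the configuration of 1.

Step 3
Reactants: 4 (R)-citramalic acid
Product: 5 2-[(4R)-2,2,4-trimethyl-5-oxo-1,3-dioxolan-4-yl]acetic acid
Conditions: 2,2-dimethoxypropane, TsOH·H2O (cat.), CH2Cl2, rt
Reagents that add atoms: 2,2-dimethoxypropane, COC(C)(C)OC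
Why: Acid-catalysed transketalisation ties the alpha-hydroxy acid unit (O10, C1) into a five-membered dioxolanone and leaves only the C8 carboxyl free, the usual way to tell apart the two carboxyl groups of malic-type acids.

Step 4
Reactants: 5 dioxolanone acid
Product: 7 (3R)-3-hydroxy-3-methyloxolan-2-one, via hydroxyethyl dioxolanone 6 (not isolated)
Conditions: BH3·THF, THF, 0 °C → rt; MeOH quench; then TsOH·H2O (5 mol %), CH2Cl2, rt
Reagents that add atoms: none
Why: Borane reduces the free carboxylic acid much faster than the dioxolanone carbonyl (chemoselective acid reduction), and acid-catalysed translactonisation of the new primary alcohol onto C1 expels acetone without touching C10.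

Step 5
Reactants: 7 hydroxy lactone
Product: 10 (2R)-2-methyl-2,4-bis(triethylsilyloxy)butanoic acid, via potassium dihydroxybutanoate 8 (not isolated), via tris-TES derivative 9 (not isolated)
Conditions: KOH (1.0 equiv), MeOH–H2O, rt, evaporate to dryness; TESCl, imidazole, DMAP (cat.), DMF, rt → 40 °C; then THF–MeOH–H2O, rt
Reagents that add atoms: potassium hydroxide, [K+].[OH-]; chlorotriethylsilane, CC[Si](Cl)(CC)CC
Why: Saponification opens the lactone, exhaustive silylation caps O8, O10 and the carboxylate before relactonisation can occur, and only the very labile silyl ester is solvolysed in aqueous methanol.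

Step 6
Reactants: 3 tertiary homoallylic alcohol; 10 bis-TES acid
Product: 13 (2S)-1-(tert-butyldiphenylsilyloxy)-2-methylpent-4-en-2-yl (2R)-2-methyl-2,4-bis(triethylsilyloxy)butanoate, via acid chloride 11 (not isolated), via lithium alkoxide 12 (not isolated)
Conditions: 10, 1-chloro-N,N,2-trimethylprop-1-en-1-amine, CH2Cl2, 0 °C; separately 3, n-BuLi, THF, −78 °C; combine at −78 °C → rt
Reagents that add atoms: none
Why: Acylation of a lithium tert-alkoxide by an acid chloride is the established route to esters with two fully substituted partners; here the chloroenamine makes the chloride without HCl so the TES ethers survive, C1 has no alpha hydrogen (no ketene, no epimerisation), the chloride is used cold at once to forestall lactonisation by O8, and the bulky TBDPS group does not migrate onto a tertiary oxygen.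

Step 7
Reactants: 13 tertiary homoallylic ester
Product: 15 (2S)-2-[(tert-butyldiphenylsilyloxy)methyl]-2-methyl-5-[(2R)-2,4-bis(triethylsilyloxy)butan-2-yl]-2,3-dihydrofuran, via C2 titanium alkylidene 14 (not isolated)
Conditions: TiCl4, TMEDA, Zn, PbCl2 (cat.), CH3CHBr2, THF–CH2Cl2, 0 → 65 °C; Et3N/aq. K2CO3 quench
Reagents that add atoms: none
Why: The reduced titanium/1,1-dibromoethane reagent (Takai–Utimoto type) behaves as a titanium ethylidene that first exchanges with the only accessible pi bond, the monosubstituted C2 alkene, releasing propene and placing titanium on C2 (14). This alkylidene adds to the C1 ester carbonyl in a [2+2] sense, and the oxatitanacyclobutane cycloreverts to the C1=C2 enol ether and a titanium oxo species. The closest known reaction type is the olefinic ester cyclisation to cyclic enol ethers with such reagents, which equals ester methylenation followed by enol ether ring-closing metathesis. Ring A closes as a five-membered ring with the new double bond endocyclic, helped by the fully substituted C4 in the tether (gem-dialkyl effect). No stereocentre is formed, and C4 and C10 cannot epimerise because neither carries hydrogen and the medium is aprotic and amine-buffered. The selectivity needed is alkene exchange before direct ethylidenation of the ester, and ester over silyl ethers: the crowding around C1 slows intermolecular attack while the tethered alkylidene reaches C1 through a five-membered arrangement, and the substrate holds no other carbonyl group or alkene.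

Step 8
Reactants: 15 dihydrofuran tris-silyl ether
Product: 16 (3R)-3-{(5S)-5-[(tert-butyldiphenylsilyloxy)methyl]-5-methyl-4,5-dihydrofuran-2-yl}-3-(triethylsilyloxy)butan-1-ol
Conditions: K2CO3 (0.3 equiv), MeOH, rt
Reagents that add atoms: none
Why: Base-catalysed methanolysis of silyl ethers follows steric access, so the unhindered primary TES ether goes well before the tertiary TES and the neopentyl TBDPS ethers, and the basic protic medium prevents both silyl migration and acid-triggered spiroketalisation of O8 onto C1.

Step 9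
Reactants: 16 primary alcohol
Product: 17 (3R)-3-{(5S)-5-[(tert-butyldiphenylsilyloxy)methyl]-5-methyl-4,5-dihydrofuran-2-yl}-3-(triethylsilyloxy)butanal (C8 aldehyde)
Conditions: (n-Pr)4N[RuO4] (5 mol %), NMO, 4 Å molecular sieves, CH2Cl2, 0 °C → rt
Reagents that add atoms: none
Why: The Ley–Griffith oxidation releases no acid and stops at the aldehyde, which suits the acid-labile ring A and the silyl ethers.

Step 10
Reactants: 18 mucobromic acid (3,4-dibromo-5-hydroxyfuran-2(5H)-one)
Product: 19 3,4,5-tribromofuran-2(5H)-one (racemic)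
Conditions: PBr3, CH2Cl2, reflux
Reagents that add atoms: phosphorus tribromide, BrP(Br)Br
Why: Mucobromic acid reacts as its cyclic pseudo-acid, whose lactol hydroxyl is exchanged for halide (pseudo-acid halide formation), and using bromide throughout avoids halogen scrambling.

Step 11
Reactants: 19 tribromobutenolide
Product: 20 dimethyl (3,4-dibromo-5-oxo-2,5-dihydrofuran-2-yl)phosphonate (racemic; ring B with C6–P, C7–Br, C11–Br)
Conditions: P(OMe)3 (1.0 equiv), toluene, 0 → 40 °C
Reagents that add atoms: trimethyl phosphite, COP(OC)OC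
Why: In this Michaelis–Arbuzov reaction the allylic, alpha-acyloxy C6–Br bond is far more reactive toward the phosphite than the two vinylic bromides, as in the preparation of phthalide 3-phosphonates from 3-bromophthalide.

Step 12
Reactants: 17 C8 aldehyde; 20 dibromobutenolide phosphonate
Product: 22 dimethyl (4-bromo-3-{(3R)-1-hydroxy-3-[(5S)-5-(TBDPS-oxymethyl)-5-methyl-4,5-dihydrofuran-2-yl]-3-(triethylsilyloxy)butyl}-5-oxo-2,5-dihydrofuran-2-yl)phosphonate (epimers at C6 and C8), via C7 alkenylchromium 21 (not isolated)
Conditions: 20 (2.5 equiv), CrCl2 (8 equiv), NiCl2 (cat.), DMF, rt; aq. NaHCO3–EDTA work-up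
Reagents that add atoms: none
Why: In this Nozaki–Hiyama–Kishi coupling zerovalent nickel inserts into the more electrophilic beta C7–Br bond (the site preferred in cross-couplings of 3,4-dibromobutenolides), and transfer to trivalent chromium gives a non-basic alkenylchromium that adds only to the aldehyde and tolerates enol ether, silyl ethers and phosphonate; C8 forms without control and is corrected in steps 13 and 14.

Step 13
Reactants: 22 C8 carbinol mixture
Product: 23 the corresponding C8 ketone (C6 epimers)
Conditions: (n-Pr)4N[RuO4] (10 mol %), NMO, 4 Å molecular sieves, CH2Cl2, rt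
Reagents that add atoms: none
Why: The acid-free Ley–Griffith oxidation erases the uncontrolled C8 centre without exposing the gamma-hydroxy enol ether to acid.

Step 14
Reactants: 23 C8 ketone
Product: 24 the (8S)-alcohol (1S,3R in the butyl chain; C6 epimers)
Conditions: (R)-Me-CBS oxazaborolidine (0.5 equiv), catecholborane, toluene, −78 °C; MeOH, then aqueous work-up at pH 7–8
Reagents that add atoms: none
Why: In the Corey–Bakshi–Shibata reduction the fully substituted ring B carbon C7 acts as the large and the C9 methylene as the small ketone substituent, so the (R)-catalyst delivers hydride to the face that gives (8S), that is O8 syn to O10; this is preferred over chelation control because CH3 and ring A on C10 differ too little in size, and catecholborane at −78 °C does not hydroborate the enol ether.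

Step 15
Reactants: 24 (8S)-alcohol
Product: 25 the (8S)-methacrylate
Conditions: methacrylic anhydride, DMAP (cat.), pyridine–CH2Cl2, BHT, 0 °C → rt
Reagents that add atoms: methacrylic anhydride, C=C(C)C(=O)OC(=O)C(C)=C
Why: DMAP-catalysed acylation proceeds with retention at C8, and the weak base pyridine keeps the acidic C6–H phosphonate largely protonated.

Step 16
Reactants: 25 methacrylate
Product: 26 the C5,C10-diol (primary C5–OH, tertiary C10–OH)
Conditions: Bu4NF–AcOH (1:1), THF, 0 °C → rt
Reagents that add atoms: none
Why: Buffered fluoride desilylation removes the TBDPS and the tertiary TES groups together under nearly neutral conditions, which the methacrylate, the phosphonate and ring A tolerate now that O8 is acylated and can no longer add to C1.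

Step 17
Reactants: 26 diol
Product: 27 the C5 aldehyde (alpha-quaternary, non-enolisable)
Conditions: (n-Pr)4N[RuO4] (10 mol %), NMO, 4 Å molecular sieves, CH2Cl2, 0 °C → rt
Reagents that add atoms: none
Why: The Ley–Griffith oxidation converts the only oxidisable alcohol (C5–OH) while the tertiary C10–OH is inert, and the amine present is too weak to start the olefination early.

Step 18
Reactants: 27 aldehyde phosphonate
Product: 28 (4S,8S,10R,5E)-11-bromo-10-hydroxy-8-methacryloyloxy-13-nor-1,4-epoxygermacra-1,5,7(11)-trien-12,6-olide (macrocyclic bromide)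
Conditions: slow addition of 27 to LiCl and DBU in MeCN (final 1 mM), rt
Reagents that add atoms: none
Why: This is an intramolecular Horner–Wadsworth–Emmons olefination under Masamune–Roush conditions, in which the strongly stabilised C6 carbanion (a 2-oxidofuran) forms with a mild base, adds reversibly to the non-enolisable C5 aldehyde and eliminates phosphate, and the bridged ten-membered ring can only accommodate C4 cis to C7, which fixes the E geometry and removes the C6 stereocentre.

Step 19
Reactants: 28 macrocyclic bromide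
Product: 29 the 13-hydroxy compound (C11–CH2OH)
Conditions: Bu3SnCH2OH, Pd(PPh3)4 (10 mol %), BHT, 1,4-dioxane, 80 °C
Reagents that add atoms: (tributylstannyl)methanol, CCCC[Sn](CCCC)(CCCC)CO
Why: Migita–Kosugi–Stille hydroxymethylation of an alpha-bromobutenolide runs under neutral conditions, the hydroxymethyl group transfers in preference to butyl, and the O8 ester on a tetrasubstituted, electron-poor alkene resists ionisation by zerovalent palladium, so C8 is not scrambled.

Step 20
Reactants: 29 13-hydroxy compound
Product: 30 target CNP0394509.2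
Conditions: Ac2O, pyridine, CH2Cl2, 0 °C
Reagents that add atoms: acetic anhydride, CC(=O)OC(C)=O
Why: Selective acetylation takes the primary allylic C13–OH, whereas the tertiary C10–OH does not react under these mild basic conditions.

Compound list
1 | (R)-2-methylglycidol | C[C@@]1(CO)CO1 | starting material
2 | tert-butyl{[(2S)-2-methyloxiran-2-yl]methoxy}diphenylsilane | C[C@@]1(CO[Si](c2ccccc2)(c2ccccc2)C(C)(C)C)CO1 | intermediate
3 | (2S)-1-(tert-butyldiphenylsilyloxy)-2-methylpent-4-en-2-ol | C=CC[C@@](C)(CO[Si](c1ccccc1)(c1ccccc1)C(C)(C)C)O | intermediate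
4 | (R)-citramalic acid | C[C@@](O)(CC(O)=O)C(O)=O | starting material
5 | 2-[(4R)-2,2,4-trimethyl-5-oxo-1,3-dioxolan-4-yl]acetic acid | C[C@]1(CC(O)=O)OC(C)(C)OC1=O | intermediate
6 | (5R)-5-(2-hydroxyethyl)-2,2,5-trimethyl-1,3-dioxolan-4-one (not isolated) | C[C@]1(CCO)OC(C)(C)OC1=O | intermediate
7 | (3R)-3-hydroxy-3-methyloxolan-2-one | C[C@@]1(O)CCOC1=O | intermediate
8 | potassium (2R)-2,4-dihydroxy-2-methylbutanoate (not isolated) | [K+].[O-]C(=O)[C@](C)(O)CCO | intermediate
9 | triethylsilyl (2R)-2-methyl-2,4-bis(triethylsilyloxy)butanoate (not isolated) | CC[Si](CC)(CC)OC(=O)[C@](C)(O[Si](CC)(CC)CC)CCO[Si](CC)(CC)CC | intermediate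
10 | (2R)-2-methyl-2,4-bis(triethylsilyloxy)butanoic acid | OC(=O)[C@](C)(O[Si](CC)(CC)CC)CCO[Si](CC)(CC)CC | intermediate
11 | (2R)-2-methyl-2,4-bis(triethylsilyloxy)butanoyl chloride (not isolated) | ClC(=O)[C@](C)(O[Si](CC)(CC)CC)CCO[Si](CC)(CC)CC | intermediate
12 | lithium (2S)-1-(tert-butyldiphenylsilyloxy)-2-methylpent-4-en-2-olate (not isolated) | C=CC[C@@](C)(CO[Si](c1ccccc1)(c1ccccc1)C(C)(C)C)[O-].[Li+] | intermediate
13 | (2S)-1-(tert-butyldiphenylsilyloxy)-2-methylpent-4-en-2-yl (2R)-2-methyl-2,4-bis(triethylsilyloxy)butanoate (key-step precursor) | C=CC[C@@](C)(CO[Si](c1ccccc1)(c1ccccc1)C(C)(C)C)OC(=O)[C@](C)(O[Si](CC)(CC)CC)CCO[Si](CC)(CC)CC | intermediate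
14 | C2 titanium alkylidene of 13, TMEDA ligand omitted (not isolated) | Cl[Ti](Cl)=CC[C@@](C)(CO[Si](c1ccccc1)(c1ccccc1)C(C)(C)C)OC(=O)[C@](C)(O[Si](CC)(CC)CC)CCO[Si](CC)(CC)CC | intermediate
15 | (2S)-2-[(tert-butyldiphenylsilyloxy)methyl]-2-methyl-5-[(2R)-2,4-bis(triethylsilyloxy)butan-2-yl]-2,3-dihydrofuran (key-step product) | CC[Si](CC)(CC)OCC[C@@](C)(O[Si](CC)(CC)CC)C1=CC[C@@](C)(CO[Si](c2ccccc2)(c2ccccc2)C(C)(C)C)O1 | intermediate
16 | C8 primary alcohol | OCC[C@@](C)(O[Si](CC)(CC)CC)C1=CC[C@@](C)(CO[Si](c2ccccc2)(c2ccccc2)C(C)(C)C)O1 | intermediate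
17 | C8 aldehyde | O=CC[C@@](C)(O[Si](CC)(CC)CC)C1=CC[C@@](C)(CO[Si](c2ccccc2)(c2ccccc2)C(C)(C)C)O1 | intermediate
18 | mucobromic acid | OC1OC(=O)C(Br)=C1Br | starting material
19 | 3,4,5-tribromofuran-2(5H)-one | BrC1OC(=O)C(Br)=C1Br | intermediate
20 | dimethyl (3,4-dibromo-5-oxo-2,5-dihydrofuran-2-yl)phosphonate | COP(=O)(OC)C1OC(=O)C(Br)=C1Br | intermediate
21 | C7 alkenylchromium dichloride from 20 (not isolated) | COP(=O)(OC)C1OC(=O)C(Br)=C1[Cr](Cl)Cl | intermediate
22 | C8 carbinol, epimers at C6 and C8 | COP(=O)(OC)C1OC(=O)C(Br)=C1C(O)C[C@@](C)(O[Si](CC)(CC)CC)C2=CC[C@@](C)(CO[Si](c3ccccc3)(c3ccccc3)C(C)(C)C)O2 | intermediate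
23 | C8 ketone, C6 epimers | COP(=O)(OC)C1OC(=O)C(Br)=C1C(=O)C[C@@](C)(O[Si](CC)(CC)CC)C2=CC[C@@](C)(CO[Si](c3ccccc3)(c3ccccc3)C(C)(C)C)O2 | intermediate
24 | (8S)-alcohol, C6 epimers | COP(=O)(OC)C1OC(=O)C(Br)=C1[C@@H](O)C[C@@](C)(O[Si](CC)(CC)CC)C2=CC[C@@](C)(CO[Si](c3ccccc3)(c3ccccc3)C(C)(C)C)O2 | intermediate
25 | (8S)-methacrylate, C6 epimers | COP(=O)(OC)C1OC(=O)C(Br)=C1[C@@H](OC(=O)C(C)=C)C[C@@](C)(O[Si](CC)(CC)CC)C2=CC[C@@](C)(CO[Si](c3ccccc3)(c3ccccc3)C(C)(C)C)O2 | intermediate
26 | C5,C10-diol, C6 epimers | COP(=O)(OC)C1OC(=O)C(Br)=C1[C@@H](OC(=O)C(C)=C)C[C@@](C)(O)C2=CC[C@@](C)(CO)O2 | intermediate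
27 | C5 aldehyde, C6 epimers | COP(=O)(OC)C1OC(=O)C(Br)=C1[C@@H](OC(=O)C(C)=C)C[C@@](C)(O)C2=CC[C@@](C)(C=O)O2 | intermediate
28 | macrocyclic C11 bromide (4S,8S,10R,5E) | C=C(C)C(=O)O[C@H]1C[C@@](C)(O)C2=CC[C@@](C)(/C=C3/OC(=O)C(Br)=C31)O2 | intermediate
29 | 13-hydroxy compound (4S,8S,10R,5E) | C=C(C)C(=O)O[C@H]1C[C@@](C)(O)C2=CC[C@@](C)(/C=C3/OC(=O)C(CO)=C31)O2 | intermediate
30 | CNP0394509.2, (4S,8S,10R,5E)-13-acetoxy-10-hydroxy-8-methacryloyloxy-1,4-epoxygermacra-1,5,7(11)-trien-12,6-olide | C=C(C)C(=O)O[C@H]1C[C@@](C)(O)C2=CC[C@@](C)(/C=C3/OC(=O)C(COC(C)=O)=C31)O2 | target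

Total step count: 20. Longest linear sequence: 16 steps (from 4 through steps 3–9 and 12–20).

Steps most likely to fail

1. Step 18 (closure of the ten-membered ring).
- What may go wrong: intermolecular olefination to dimers and oligomers may outrun the strained closure. The addition to the hindered C5 aldehyde may stay reversible without elimination. Prolonged base may cause acyl migration from O8.
- Fallback (sets out from 17 and 18, returns at 28): the phosphonate is given up and C5–C6 is first made as a single bond.
- NaBH4 reduction of 18 gives 3,4-dibromofuran-2(5H)-one F1, which is coupled with 17 under the conditions of step 12 to the carbinol F2.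
- The operations of steps 13–17 then lead through the ketone F3, the (8S)-alcohol F4, the methacrylate F5 and the diol F6 to the aldehyde F7.
- TESOTf and i-Pr2NEt in dilute CH2Cl2 silylate O10 and convert ring B into the 2-silyloxyfuran F8.
- F8 closes by an intramolecular vinylogous Mukaiyama aldol addition to the macrocyclic silyl aldol F9.
- DBU in the same flask expels triethylsilanolate by an E1cB path and gives the 10-O-TES macrocycle F10, in which the ring again allows only C4 cis to C7.
- Bu4NF–AcOH then returns to 28.

2. Step 12 (Ni/Cr coupling).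
- What may go wrong: the acidic C6–H of a second molecule of 20 may protonate the alkenylchromium. Divalent chromium may reductively debrominate the electron-poor dibromide. Insertion may also occur at C11–Br. The crowded alkenylchromium may add sluggishly.
- Fallback (sets out from 20 and 17, returns at 22): ring B is masked as its aromatic tautomer and used as a preformed Grignard reagent.
- TIPSOTf and Et3N convert 20 into dimethyl [3,4-dibromo-5-(triisopropylsilyloxy)furan-2-yl]phosphonate F11, which has no acidic hydrogen.
- i-PrMgCl·LiCl in THF at −40 °C exchanges the bromine next to the chelating, electron-withdrawing phosphoryl group and gives the furylmagnesium chloride F12. This is metal–halogen exchange of a bromo-2-silyloxyfuran.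
- Addition to 17 gives the furyl carbinol F13.
- One equivalent of Bu4NF–AcOH at −78 °C cleaves only the enol-type O–Si bond and releases 22.

3. Step 7 (olefin–ester cyclisation).
- What may go wrong: the tethered alkylidene may fail to engage the crowded C1 carbonyl, so the alkene is merely converted into a propenyl group. TES ethers may be lost to Lewis acidic titanium and zinc salts at 65 °C. The product may hydrolyse on work-up.
- Fallback (sets out from 13, returns at 15): the two events are separated.
- Cp2TiMe2 in toluene at 80 °C delivers the smallest possible alkylidene, Cp2Ti=CH2. It methylenates C1 under halide-free conditions to the acyclic enol ether diene F14.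
- Ring-closing metathesis with the second-generation Grubbs catalyst RuCl2(=CHPh)(PCy3)(SIMes) in toluene at 70 °C then forms the same C1=C2 bond and gives 15.

Further compounds
F1 | step 18 | 3,4-dibromofuran-2(5H)-one | O=C1OCC(Br)=C1Br
F2 | step 18 | C8 carbinol without phosphonate (C8 epimers) | O=C1OCC(C(O)C[C@@](C)(O[Si](CC)(CC)CC)C2=CC[C@@](C)(CO[Si](c3ccccc3)(c3ccccc3)C(C)(C)C)O2)=C1Br
F3 | step 18 | C8 ketone without phosphonate | O=C1OCC(C(=O)C[C@@](C)(O[Si](CC)(CC)CC)C2=CC[C@@](C)(CO[Si](c3ccccc3)(c3ccccc3)C(C)(C)C)O2)=C1Br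
F4 | step 18 | (8S)-alcohol without phosphonate | O=C1OCC([C@@H](O)C[C@@](C)(O[Si](CC)(CC)CC)C2=CC[C@@](C)(CO[Si](c3ccccc3)(c3ccccc3)C(C)(C)C)O2)=C1Br
F5 | step 18 | (8S)-methacrylate without phosphonate | O=C1OCC([C@@H](OC(=O)C(C)=C)C[C@@](C)(O[Si](CC)(CC)CC)C2=CC[C@@](C)(CO[Si](c3ccccc3)(c3ccccc3)C(C)(C)C)O2)=C1Br
F6 | step 18 | C5,C10-diol without phosphonate | O=C1OCC([C@@H](OC(=O)C(C)=C)C[C@@](C)(O)C2=CC[C@@](C)(CO)O2)=C1Br
F7 | step 18 | C5 aldehyde without phosphonate | O=C1OCC([C@@H](OC(=O)C(C)=C)C[C@@](C)(O)C2=CC[C@@](C)(C=O)O2)=C1Br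
F8 | step 18 | 2-(triethylsilyloxy)furan aldehyde, O10 silylated | CC[Si](CC)(CC)Oc1occ([C@@H](OC(=O)C(C)=C)C[C@@](C)(O[Si](CC)(CC)CC)C2=CC[C@@](C)(C=O)O2)c1Br
F9 | step 18 | macrocyclic C5 silyl aldol (C5 and C6 undefined) | C=C(C)C(=O)O[C@H]1C[C@@](C)(O[Si](CC)(CC)CC)C2=CC[C@@](C)(C(O[Si](CC)(CC)CC)C3OC(=O)C(Br)=C31)O2
F10 | step 18 | 10-O-TES ether of 28 | C=C(C)C(=O)O[C@H]1C[C@@](C)(O[Si](CC)(CC)CC)C2=CC[C@@](C)(/C=C3/OC(=O)C(Br)=C31)O2
F11 | step 12 | dimethyl [3,4-dibromo-5-(triisopropylsilyloxy)furan-2-yl]phosphonate | COP(=O)(OC)c1oc(O[Si](C(C)C)(C(C)C)C(C)C)c(Br)c1Br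
F12 | step 12 | [4-bromo-2-(dimethoxyphosphoryl)-5-(triisopropylsilyloxy)furan-3-yl]magnesium chloride | COP(=O)(OC)c1oc(O[Si](C(C)C)(C(C)C)C(C)C)c(Br)c1[Mg]Cl
F13 | step 12 | furyl carbinol (C8 epimers) | COP(=O)(OC)c1oc(O[Si](C(C)C)(C(C)C)C(C)C)c(Br)c1C(O)C[C@@](C)(O[Si](CC)(CC)CC)C2=CC[C@@](C)(CO[Si](c3ccccc3)(c3ccccc3)C(C)(C)C)O2
F14 | step 7 | acyclic enol ether diene (C1 methylenated 13) | C=CC[C@@](C)(CO[Si](c1ccccc1)(c1ccccc1)C(C)(C)C)OC(=C)[C@](C)(O[Si](CC)(CC)CC)CCO[Si](CC)(CC)CC
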